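## Retrosynthetic overview

1. Numbering (target positions): ring A = C1(CH3)=C2H–C3H–C8H–C9H–C10, ring B = C3–C4H2–C5H(CH3)–C6H(OH)–C7H(CH3)–C8, α = face of H-3 and H-8. End game: Suzuki union of a C9 (Z)-alkenyl boronate with (2E,4Z)-5-iodo-4-methylpenta-2,4-dienoic acid; the C10 exocyclic enone by Meyer–Schuster rearrangement of an alkynyl carbinol.
2. Ring B is disconnected at C3–C4 by an anionic oxy-Cope transform that re-forms C6–C1. The enabling feature: the C6 oxygen and the C1=C2 double bond of ring A are 1,6-related through C5–C4–C3 (a δ,ε-unsaturated ketone at the C6 ketone level) across a cis ring fusion, so the decalin is the [3,3] product of a 2-isopropenylbicyclo[2.2.2]oct-5-en-2-ol that already contains ring A.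
3. That bicyclooctenone is (S)-carvone folded back on itself (10-chlorination, dienolate C-alkylation forming C1–C10). The carvone carbonyl becomes C6, its stereocentre C8, its ring methyl the C1 methyl, and its isopropenyl group C9, C10 and the first side-chain carbon.
4. Ring order: carvone ring (sacrificial, opened in the key step) → ring A (step 6) → ring B (step 8, the last ring closed).
5. Stereo relay from the single bought centre C8: C3 in the key step (cis fusion), C5 and C7 by enolate equilibration, C6 by convex-face hydride, C9 by equilibration next to the C10 ketone.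

Key step: step 8

Remark: decalin intermediates are named with the target numbering above; the C10 carbinol centre made in step 13 is destroyed in step 16, so its configuration is left open and both epimers are carried.

## Route

Step 1
Reactants: 1 prop-2-yn-1-ol
Product: 3 (Z)-3-iodo-2-methylprop-2-en-1-ol, via alkenylmagnesium alkoxide 2 (not isolated)
Conditions: MeMgBr (2.5 equiv), CuI (10 mol %), THF, 0 °C → rt; then I2, −20 °C → rt
Reagents that add atoms: methylmagnesium bromide C[Mg]Br; iodine II
Why: Copper-catalysed anti-carbomagnesiation of the propargylic alkoxide places magnesium cis to the CH2O group through a magnesium chelate, and iodinolysis with retention should give the Z-iodide (carbometalation of an alkynol).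

Step 2
Reactants: 3 (Z)-3-iodo-2-methylprop-2-en-1-ol; 4 methyl (triphenylphosphoranylidene)acetate
Product: 6 methyl (2E,4Z)-5-iodo-4-methylpenta-2,4-dienoate, via (Z)-3-iodo-2-methylprop-2-enal 5 (not isolated)
Conditions: MnO2, CH2Cl2, rt
Reagents that add atoms: none
Why: MnO2 oxidation of the allylic alcohol with in situ Wittig olefination by the stabilised ylide should give the E-enoate without handling the isomerisation-prone Z-enal (tandem oxidation–Wittig reaction).

Step 3
Reactants: 6 methyl (2E,4Z)-5-iodo-4-methylpenta-2,4-dienoate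
Product: 7 (2E,4Z)-5-iodo-4-methylpenta-2,4-dienoic acid
Conditions: LiOH, THF/H2O, 0 °C → rt; then 1 M HCl
Reagents that add atoms: lithium hydroxide [Li+].[OH-]
Why: Mild saponification of the methyl ester should leave both alkene geometries and the vinyl iodide untouched.

Step 4
Reactants: 8 bis[(pinacolato)boryl]methane
Product: 10 1,1-bis[(pinacolato)boryl]ethane, via lithiated diborylmethane 9 (not isolated)
Conditions: lithium 2,2,6,6-tetramethylpiperidide, THF, 0 °C; then MeI
Reagents that add atoms: iodomethane CI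
Why: The proton between two boron atoms is acidic enough for the hindered amide base, and the boron-stabilised carbanion should be C-methylated (alkylation of a geminal diboryl carbanion).

Step 5
Reactants: 11 (S)-carvone
Product: 12 (S)-5-(3-chloroprop-1-en-2-yl)-2-methylcyclohex-2-en-1-one (10-chlorocarvone)
Conditions: Ca(OCl)2, solid CO2, CH2Cl2/H2O, 0 °C
Reagents that add atoms: calcium hypochlorite [Ca+2].[O-]Cl.[O-]Cl
Why: HOCl generated in situ reacts in an ene-type chlorination only with the electron-rich 1,1-disubstituted alkene (the enone alkene is inert), which should give the allylic chloride with the stereocentre untouched.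

Step 6
Reactants: 12 (S)-10-chlorocarvone
Product: 13 (1R,4R)-1-methyl-8-methylidenebicyclo[2.2.2]oct-5-en-2-one
Conditions: t-BuOK, t-BuOH/THF, 0 °C → rt
Reagents that add atoms: none
Why: Under equilibrating conditions the linear dienolate alkylates through its α carbon (target C1) in an intramolecular SN2 displacement, the only mode that gives a six-membered ring (α′ or γ attack would give cyclobutanes), so ring A and the quaternary bridgehead should form with the bridgehead configuration dictated by the carvone stereocentre.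

Step 7
Reactants: 13 (1R,4R)-1-methyl-8-methylidenebicyclo[2.2.2]oct-5-en-2-one; 14 isopropenylmagnesium bromide
Product: 15 (1R,2R,4R)-1-methyl-8-methylidene-2-(prop-1-en-2-yl)bicyclo[2.2.2]oct-5-en-2-ol
Conditions: CeCl3, THF, −78 → 0 °C
Reagents that add atoms: none
Why: The alkenylcerium reagent formed from the Grignard reagent and CeCl3 adds 1,2 without enolisation, and attack from the less hindered face syn to the C5=C6 bridge should place the isopropenyl group syn to that bridge, as the [3,3] shift requires (organocerium carbonyl addition).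

Step 8
Reactants: 15 (1R,2R,4R)-1-methyl-8-methylidene-2-(prop-1-en-2-yl)bicyclo[2.2.2]oct-5-en-2-ol
Product: 17 1,5-dimethyl-9-methylidene-cis-bicyclo[4.4.0]dec-1-en-6-one (C5 epimers), via potassium enolate 16 (not isolated)
Conditions: KH, 18-crown-6, THF, 0 °C → rt; then H2O
Reagents that add atoms: none
Why: The potassium alkoxide of 15 should undergo an anionic oxy-Cope ([3,3]) rearrangement through the boat-like six-centre array that the bicyclo[2.2.2]octene enforces: the isopropenyl CH2 (C4) bonds to C3 of the etheno bridge while the C6–C1 bond breaks, giving enolate 16 and the C1=C2 double bond. The closest known reaction type is the anionic oxy-Cope rearrangement of 2-vinylbicyclo[2.2.2]oct-5-en-2-ols to cis-fused octalones. Ring B is closed by this suprafacial [3,3] shift and not by a Baldwin-type cyclisation, and the sacrificial carvone ring is opened in the same event, so rings A and B emerge together as the decalin. The new stereocentre C3 is controlled by the bridgehead C8, because C4 can only reach the face of C3 that is syn to the carbinol bridge, which forces H-3 and H-8 cis; C5 arises on protonation of 16 and is corrected in step 9. The step needs the isopropenyl group syn to the C2=C3 bridge, which the facial selectivity of step 7 secures, and it needs [3,3] to win over fragmentation, which the charge-accelerated cleavage of the bond to the quaternary allylic C1 secures.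

Step 9
Reactants: 17 1,5-dimethyl-9-methylidene-cis-bicyclo[4.4.0]dec-1-en-6-one
Product: 19 1,5α,7α-trimethyl-9-methylidene-cis-bicyclo[4.4.0]dec-1-en-6-one, via lithium enolate 18 (not isolated)
Conditions: LiN(i-Pr)2, THF, −78 °C; MeI, −78 → 0 °C; then NaOMe, MeOH, rt
Reagents that add atoms: iodomethane CI
Why: Kinetic deprotonation should occur at the C7 methylene and not at the methyl-bearing C5, the enolate is C-methylated, and NaOMe then equilibrates both α-centres to the 5α,7α isomer in which both methyls are equatorial, because either epimer would place a methyl syn-axial to C2 (enolate alkylation followed by thermodynamic epimerisation).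

Step 10
Reactants: 19 1,5α,7α-trimethyl-9-methylidene-cis-bicyclo[4.4.0]dec-1-en-6-one
Product: 20 1,5α,7α-trimethyl-9-methylidene-cis-bicyclo[4.4.0]dec-1-en-6β-ol
Conditions: NaBH4, MeOH, −20 °C
Reagents that add atoms: none
Why: Hydride should attack the C6 carbonyl axially from the convex α face of the cis-decalin, away from ring A, which gives the equatorial 6β alcohol (borohydride reduction under steric approach control).

Step 11
Reactants: 20 1,5α,7α-trimethyl-9-methylidene-cis-bicyclo[4.4.0]dec-1-en-6β-ol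
Product: 22 6β-hydroxy-1,5α,7α-trimethyl-9-methylidene-cis-bicyclo[4.4.0]dec-1-en-10-one, via bis-allylic alcohol 21 (not isolated)
Conditions: SeO2 (cat.), t-BuOOH, CH2Cl2, rt; then MnO2, CH2Cl2, rt
Reagents that add atoms: tert-butyl hydroperoxide CC(C)(C)OO
Why: The selenium dioxide ene reaction and [2,3] shift should hydroxylate the ring CH2 at C10, the only doubly allylic position and the one on the more substituted alkene terminus, and MnO2 then oxidises only this bis-allylic alcohol and leaves the C6 alcohol (allylic oxidation).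

Step 12
Reactants: 22 6β-hydroxy-1,5α,7α-trimethyl-9-methylidene-cis-bicyclo[4.4.0]dec-1-en-10-one
Product: 24 6β-hydroxy-9α-(hydroxymethyl)-1,5α,7α-trimethyl-cis-bicyclo[4.4.0]dec-1-en-10-one, via boryl ketone 23 (not isolated)
Conditions: CuCl (cat.), NaOt-Bu (cat.), DPEphos, B2pin2, MeOH, THF, rt; then NaBO3·4H2O, THF/H2O, rt
Reagents that add atoms: bis(pinacolato)diboron CC1(C)OB(OC1(C)C)B1OC(C)(C)C(C)(C)O1; sodium perborate [Na+].[Na+].O[B-]1(O)OO[B-](O)(O)OO1
Why: The copper boryl species should add to the unhindered exocyclic CH2 terminus of the cross-conjugated dienone in preference to the ring terminus, perborate oxidises the C–B bond, and C9, now α to the ketone, should settle in the 9α configuration trans to C7, since the 9β epimer would press its CH2OH group against the C7 methyl (copper-catalysed conjugate borylation and oxidation).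

Step 13
Reactants: 24 6β-hydroxy-9α-(hydroxymethyl)-1,5α,7α-trimethyl-cis-bicyclo[4.4.0]dec-1-en-10-one; 25 tert-butyldimethyl(prop-2-yn-1-yloxy)silane
Product: 26 10-[3-(tert-butyldimethylsilyloxy)prop-1-ynyl]-9α-(hydroxymethyl)-1,5α,7α-trimethyl-cis-bicyclo[4.4.0]dec-1-ene-6β,10-diol (C10 epimers)
Conditions: 25, n-BuLi, THF, −78 °C; CeCl3; then 24, −78 °C
Reagents that add atoms: none
Why: The weakly basic alkynylcerium reagent, used in excess to cover the two hydroxyl groups, should add 1,2 to the hindered enone without enolisation or retro-aldol loss of formaldehyde; the new C10 carbinol centre is of no consequence (organocerium addition).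

Step 14
Reactants: 26 propargylic triol
Product: 27 10-[3-(tert-butyldimethylsilyloxy)prop-1-ynyl]-6β,10-dihydroxy-1,5α,7α-trimethyl-cis-bicyclo[4.4.0]dec-1-ene-9α-carbaldehyde
Conditions: TEMPO (cat.), PhI(OAc)2, CH2Cl2, rt
Reagents that add atoms: none
Why: The oxoammonium oxidant should oxidise only the primary alcohol and leave the hindered secondary and the tertiary alcohols (TEMPO/PhI(OAc)2 oxidation).

Step 15
Reactants: 27 C9 aldehyde; 10 1,1-bis[(pinacolato)boryl]ethane
Product: 28 10-[3-(tert-butyldimethylsilyloxy)prop-1-ynyl]-9α-[(Z)-2-(pinacolatoboryl)prop-1-enyl]-1,5α,7α-trimethyl-cis-bicyclo[4.4.0]dec-1-ene-6β,10-diol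
Conditions: 10, lithium 2,2,6,6-tetramethylpiperidide, THF, 0 °C; then 27, −78 °C → rt
Reagents that add atoms: none
Why: Addition of the lithiated geminal diboronate to the aldehyde and syn elimination of the boron–oxygen unit (boron–Wittig reaction) should give the trisubstituted alkenyl boronate with the C9 substituent trans to the remaining boryl group, the two alkoxides being covered by excess reagent at low temperature.

Step 16
Reactants: 28 alkenyl boronate carbinol
Product: 29 (E)-10-[3-(tert-butyldimethylsilyloxy)-2-oxopropylidene]-9α-[(Z)-2-(pinacolatoboryl)prop-1-enyl]-1,5α,7α-trimethyl-cis-bicyclo[4.4.0]dec-1-en-6β-ol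
Conditions: Ph3PAuNTf2 (cat.), MeOH (1 equiv), toluene, rt
Reagents that add atoms: none
Why: Gold-catalysed Meyer–Schuster rearrangement should move the tertiary hydroxyl oxygen to the distal alkyne carbon and give the exocyclic enone, which equilibrates to the geometry with the acyl group syn to C9 because the other isomer suffers allylic strain with the C1 methyl.

Step 17
Reactants: 29 dienone alkenyl boronate; 7 (2E,4Z)-5-iodo-4-methylpenta-2,4-dienoic acid
Product: 30 (2E,4Z,6E)-7-[(E)-10-[3-(tert-butyldimethylsilyloxy)-2-oxopropylidene]-6β-hydroxy-1,5α,7α-trimethyl-cis-bicyclo[4.4.0]dec-1-en-9α-yl]-4,6-dimethylhepta-2,4,6-trienoic acid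
Conditions: Pd(dppf)Cl2 (cat.), K3PO4, THF/H2O, rt
Reagents that add atoms: none
Why: Suzuki–Miyaura coupling proceeds with retention at both alkenyl partners and should give the (2E,4Z,6E)-trienoic acid, with mild base at room temperature chosen to spare the C9 centre.

Step 18
Reactants: 30 silyl ether of the target
Product: 31 CNP0219601.2 (target)
Conditions: HF·pyridine, pyridine, THF, 0 °C → rt
Reagents that add atoms: none
Why: Buffered HF·pyridine should cleave the primary silyl ether next to the ketone without touching the dienone or the trienoic acid (desilylation).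

## Compound list

1 | prop-2-yn-1-ol | C#CCO | starting material
2 | alkenylmagnesium alkoxide, (Z)-BrMgCH=C(CH3)CH2OMgBr | Br[Mg]/C=C(/C)CO[Mg]Br | intermediate
3 | (Z)-3-iodo-2-methylprop-2-en-1-ol | I/C=C(/C)CO | intermediate
4 | methyl (triphenylphosphoranylidene)acetate | COC(=O)C=P(c1ccccc1)(c1ccccc1)c1ccccc1 | starting material
5 | (Z)-3-iodo-2-methylprop-2-enal | I/C=C(/C)C=O | intermediate
6 | methyl (2E,4Z)-5-iodo-4-methylpenta-2,4-dienoate | COC(=O)/C=C/C(C)=C\I | intermediate
7 | (2E,4Z)-5-iodo-4-methylpenta-2,4-dienoic acid | OC(=O)/C=C/C(C)=C\I | intermediate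
8 | bis[(pinacolato)boryl]methane | C(B1OC(C)(C)C(C)(C)O1)B1OC(C)(C)C(C)(C)O1 | starting material
9 | lithiated bis[(pinacolato)boryl]methane | [Li]C(B1OC(C)(C)C(C)(C)O1)B1OC(C)(C)C(C)(C)O1 | intermediate
10 | 1,1-bis[(pinacolato)boryl]ethane | CC(B1OC(C)(C)C(C)(C)O1)B1OC(C)(C)C(C)(C)O1 | intermediate
11 | (S)-carvone | CC1=CC[C@@H](CC1=O)C(C)=C | starting material
12 | (S)-5-(3-chloroprop-1-en-2-yl)-2-methylcyclohex-2-en-1-one (10-chlorocarvone) | CC1=CC[C@@H](CC1=O)C(=C)CCl | intermediate
13 | (1R,4R)-1-methyl-8-methylidenebicyclo[2.2.2]oct-5-en-2-one | C[C@@]12C=C[C@@H](CC1=O)C(=C)C2 | intermediate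
14 | isopropenylmagnesium bromide | CC(=C)[Mg]Br | starting material
15 | (1R,2R,4R)-1-methyl-8-methylidene-2-(prop-1-en-2-yl)bicyclo[2.2.2]oct-5-en-2-ol (isopropenyl syn to the C5=C6 bridge) | C[C@@]12C=C[C@@H](C[C@@]1(O)C(C)=C)C(=C)C2 | intermediate
16 | potassium 1,5-dimethyl-9-methylidene-cis-bicyclo[4.4.0]deca-1,5-dien-6-olate (H-3α, H-8α) | CC1=C[C@H]2CC(C)=C([O-])C[C@H]2C(=C)C1.[K+] | intermediate
17 | 1,5-dimethyl-9-methylidene-cis-bicyclo[4.4.0]dec-1-en-6-one (H-3α, H-8α; C5 epimers) | CC1=C[C@H]2CC(C)C(=O)C[C@H]2C(=C)C1 | intermediate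
18 | lithium 1,5-dimethyl-9-methylidene-cis-bicyclo[4.4.0]deca-1,6-dien-6-olate | CC1=C[C@H]2CC(C)C(O[Li])=C[C@H]2C(=C)C1 | intermediate
19 | 1,5α,7α-trimethyl-9-methylidene-cis-bicyclo[4.4.0]dec-1-en-6-one | CC1=C[C@H]2C[C@H](C)C(=O)[C@H](C)[C@H]2C(=C)C1 | intermediate
20 | 1,5α,7α-trimethyl-9-methylidene-cis-bicyclo[4.4.0]dec-1-en-6β-ol | CC1=C[C@H]2C[C@H](C)[C@@H](O)[C@H](C)[C@H]2C(=C)C1 | intermediate
21 | 1,5α,7α-trimethyl-9-methylidene-cis-bicyclo[4.4.0]dec-1-ene-6β,10-diol (C10 epimers) | CC1=C[C@H]2C[C@H](C)[C@@H](O)[C@H](C)[C@H]2C(=C)C1O | intermediate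
22 | 6β-hydroxy-1,5α,7α-trimethyl-9-methylidene-cis-bicyclo[4.4.0]dec-1-en-10-one | CC1=C[C@H]2C[C@H](C)[C@@H](O)[C@H](C)[C@H]2C(=C)C1=O | intermediate
23 | 6β-hydroxy-1,5α,7α-trimethyl-9-[(pinacolatoboryl)methyl]-cis-bicyclo[4.4.0]dec-1-en-10-one (C9 epimers) | CC1=C[C@H]2C[C@H](C)[C@@H](O)[C@H](C)[C@H]2C(CB3OC(C)(C)C(C)(C)O3)C1=O | intermediate
24 | 6β-hydroxy-9α-(hydroxymethyl)-1,5α,7α-trimethyl-cis-bicyclo[4.4.0]dec-1-en-10-one | CC1=C[C@H]2C[C@H](C)[C@@H](O)[C@H](C)[C@H]2[C@H](CO)C1=O | intermediate
25 | tert-butyldimethyl(prop-2-yn-1-yloxy)silane | C#CCO[Si](C)(C)C(C)(C)C | starting material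
26 | 10-[3-(tert-butyldimethylsilyloxy)prop-1-ynyl]-9α-(hydroxymethyl)-1,5α,7α-trimethyl-cis-bicyclo[4.4.0]dec-1-ene-6β,10-diol (C10 epimers) | CC1=C[C@H]2C[C@H](C)[C@@H](O)[C@H](C)[C@H]2[C@H](CO)C1(O)C#CCO[Si](C)(C)C(C)(C)C | intermediate
27 | 10-[3-(tert-butyldimethylsilyloxy)prop-1-ynyl]-6β,10-dihydroxy-1,5α,7α-trimethyl-cis-bicyclo[4.4.0]dec-1-ene-9α-carbaldehyde (C10 epimers) | CC1=C[C@H]2C[C@H](C)[C@@H](O)[C@H](C)[C@H]2[C@H](C=O)C1(O)C#CCO[Si](C)(C)C(C)(C)C | intermediate
28 | 10-[3-(tert-butyldimethylsilyloxy)prop-1-ynyl]-9α-[(Z)-2-(pinacolatoboryl)prop-1-enyl]-1,5α,7α-trimethyl-cis-bicyclo[4.4.0]dec-1-ene-6β,10-diol (C10 epimers; C9 trans to boron) | CC1=C[C@H]2C[C@H](C)[C@@H](O)[C@H](C)[C@H]2[C@H](/C=C(C)/B3OC(C)(C)C(C)(C)O3)C1(O)C#CCO[Si](C)(C)C(C)(C)C | intermediate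
29 | (E)-10-[3-(tert-butyldimethylsilyloxy)-2-oxopropylidene]-9α-[(Z)-2-(pinacolatoboryl)prop-1-enyl]-1,5α,7α-trimethyl-cis-bicyclo[4.4.0]dec-1-en-6β-ol (acyl group syn to C9) | CC1=C[C@H]2C[C@H](C)[C@@H](O)[C@H](C)[C@H]2[C@H](/C=C(C)/B3OC(C)(C)C(C)(C)O3)/C1=C\C(=O)CO[Si](C)(C)C(C)(C)C | intermediate
30 | (2E,4Z,6E)-7-[(E)-10-[3-(tert-butyldimethylsilyloxy)-2-oxopropylidene]-6β-hydroxy-1,5α,7α-trimethyl-cis-bicyclo[4.4.0]dec-1-en-9α-yl]-4,6-dimethylhepta-2,4,6-trienoic acid | CC1=C[C@H]2C[C@H](C)[C@@H](O)[C@H](C)[C@H]2[C@H](/C=C(C)/C=C(C)\C=C\C(=O)O)/C1=C\C(=O)CO[Si](C)(C)C(C)(C)C | intermediate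
31 | CNP0219601.2: (2E,4Z,6E)-7-[(E)-6β-hydroxy-10-(3-hydroxy-2-oxopropylidene)-1,5α,7α-trimethyl-cis-bicyclo[4.4.0]dec-1-en-9α-yl]-4,6-dimethylhepta-2,4,6-trienoic acid | CC1=C[C@H]2C[C@H](C)[C@@H](O)[C@H](C)[C@H]2[C@H](/C=C(C)/C=C(C)\C=C\C(=O)O)/C1=C\C(=O)CO | target

## Step count and risks

Total step count: 18. Longest linear sequence: 14 steps (steps 5–18, from (S)-carvone).

Steps most likely to fail:

1. Step 11: poor site selectivity of the allylic C–H oxidation (C10 against the C1 methyl or the ring-fusion C–H), or oligomerisation of the cross-conjugated methylene dienone once formed. Fallback: put the C10 oxygen in before the rearrangement, where only one non-bridgehead allylic CH2 exists. From 13, SeO2 (cat.)/t-BuOOH should give the allylic alcohol 7-hydroxy-1-methyl-8-methylidenebicyclo[2.2.2]oct-5-en-2-one F1. 4-Methoxybenzyl trichloroacetimidate with La(OTf)3 (cat.) then gives the 4-methoxybenzyl ether F2, a group that cannot migrate under KH. Addition of 14 with CeCl3 gives the carbinol F3, KH/18-crown-6 the cis-decalin ketone F4, LiN(i-Pr)2/MeI then NaOMe the dimethyl ketone F5, and NaBH4 the alcohol F6. DDQ in wet CH2Cl2 removes the ether and the route is rejoined at 21.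

2. Step 16: ionisation of the tertiary allylic–propargylic carbinol and loss of water toward C9 in place of the 1,3-oxygen shift. Fallback: a stepwise hydration–elimination without gold. From 28 the Suzuki coupling with 7 (conditions of step 17) is run first to give the triene acid carbinol F7. Alkyne-selective trans-hydrosilylation with (EtO)3SiH and [Cp*Ru(MeCN)3]PF6 (cat.) should give the vinylsilane F8, with silicon on the carbon remote from the carbinol. Tamao–Fleming oxidation (KF, KHCO3, H2O2) gives the β-hydroxy ketone F9, and trifluoroacetylation with E1cB elimination (trifluoroacetic anhydride, Et3N; aqueous NaHCO3 work-up) rejoins the route at 30.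

3. Step 12: boryl addition to the ring enone terminus, or dimerisation of the methylene ketone before the addition. Fallback: an oxygen nucleophile in place of boron. From 22, PMe3-catalysed oxa-Michael addition of 4-methoxybenzyl alcohol should give the ether 6β-hydroxy-9α-[(4-methoxybenzyloxy)methyl]-1,5α,7α-trimethyl-cis-bicyclo[4.4.0]dec-1-en-10-one F10, and DDQ in wet CH2Cl2 rejoins the route at 24.

Further compounds

F1 | step 11 | 7-hydroxy-1-methyl-8-methylidenebicyclo[2.2.2]oct-5-en-2-one (C7 epimers) | C[C@@]12C=C[C@@H](CC1=O)C(=C)C2O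
F2 | step 11 | 7-(4-methoxybenzyloxy)-1-methyl-8-methylidenebicyclo[2.2.2]oct-5-en-2-one | C[C@@]12C=C[C@@H](CC1=O)C(=C)C2OCc3ccc(OC)cc3
F3 | step 11 | 7-(4-methoxybenzyloxy)-1-methyl-8-methylidene-2-(prop-1-en-2-yl)bicyclo[2.2.2]oct-5-en-2-ol | C[C@@]12C=C[C@@H](C[C@@]1(O)C(C)=C)C(=C)C2OCc3ccc(OC)cc3
F4 | step 11 | 10-(4-methoxybenzyloxy)-1,5-dimethyl-9-methylidene-cis-bicyclo[4.4.0]dec-1-en-6-one (C5 epimers) | CC1=C[C@H]2CC(C)C(=O)C[C@H]2C(=C)C1OCc3ccc(OC)cc3
F5 | step 11 | 10-(4-methoxybenzyloxy)-1,5α,7α-trimethyl-9-methylidene-cis-bicyclo[4.4.0]dec-1-en-6-one | CC1=C[C@H]2C[C@H](C)C(=O)[C@H](C)[C@H]2C(=C)C1OCc3ccc(OC)cc3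
F6 | step 11 | 10-(4-methoxybenzyloxy)-1,5α,7α-trimethyl-9-methylidene-cis-bicyclo[4.4.0]dec-1-en-6β-ol | CC1=C[C@H]2C[C@H](C)[C@@H](O)[C@H](C)[C@H]2C(=C)C1OCc3ccc(OC)cc3
F7 | step 16 | (2E,4Z,6E)-7-[10-[3-(tert-butyldimethylsilyloxy)prop-1-ynyl]-6β,10-dihydroxy-1,5α,7α-trimethyl-cis-bicyclo[4.4.0]dec-1-en-9α-yl]-4,6-dimethylhepta-2,4,6-trienoic acid | CC1=C[C@H]2C[C@H](C)[C@@H](O)[C@H](C)[C@H]2[C@H](/C=C(C)/C=C(C)\C=C\C(=O)O)C1(O)C#CCO[Si](C)(C)C(C)(C)C
F8 | step 16 | vinylsilane from F7: 10-[(Z)-3-(tert-butyldimethylsilyloxy)-2-(triethoxysilyl)prop-1-enyl] carbinol | CC1=C[C@H]2C[C@H](C)[C@@H](O)[C@H](C)[C@H]2[C@H](/C=C(C)/C=C(C)\C=C\C(=O)O)C1(O)/C=C(/CO[Si](C)(C)C(C)(C)C)[Si](OCC)(OCC)OCC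
F9 | step 16 | β-hydroxy ketone: 10-[3-(tert-butyldimethylsilyloxy)-2-oxopropyl] carbinol of the triene acid | CC1=C[C@H]2C[C@H](C)[C@@H](O)[C@H](C)[C@H]2[C@H](/C=C(C)/C=C(C)\C=C\C(=O)O)C1(O)CC(=O)CO[Si](C)(C)C(C)(C)C
F10 | step 12 | 6β-hydroxy-9α-[(4-methoxybenzyloxy)methyl]-1,5α,7α-trimethyl-cis-bicyclo[4.4.0]dec-1-en-10-one | CC1=C[C@H]2C[C@H](C)[C@@H](O)[C@H](C)[C@H]2[C@H](COCc3ccc(OC)cc3)C1=O
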